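A direct plan would start from (S)-linalool A1, turn its vinyl group into a methyl ketone and its prenyl end into an isopropenyl ketone to reach enedione A2, add an isopropyl alkyne by conjugate addition, close the seven-membered ring by rhodium-carbenoid cyclopropanation of a silyl enol ether and fluoride opening (diazoketone A3 to cycloheptanedione A4), close the cyclopentenone by alkyne hydration and aldol condensation, reduce the enone carbonyl and end with a double angeloylation of diol A5.
Its weakest steps would be three.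
(a) The singlet-oxygen ene reaction and dehydration that would make A2: the two allylic hydroperoxides would form in about equal amounts, so half the material would be lost in a run of functional-group changes that builds no ring and no stereocentre.
(b) The carbenoid cyclopropanation and ring opening that would give A4: the quaternary carbon C8a would be set only by the carbinol centre inherited from A1, four atoms away in a flexible chain, so the ring closure and its stereocentre would rest on a modest preference.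
(c) The final esterification of A5: a hindered tertiary α-ketol oxygen would have to be acylated with angelic anhydride on the most precious material, where Z-to-E isomerisation, α-ketol shift and incomplete acylation all threaten.

**Plan of the new route**
1. The C2 ester and the C7 ketone are removed last (acylation of a secondary allylic alcohol, oxidation of a C7 carbinol); the C3=C3a alkene and the C7 oxygen are traced to an oxygen bridge C3a–O–C7, and the C6 methyl and ester to a C6 ketone.
2. The resulting 3a,7-epoxyazulen-6-one is cut at C3a–C8a and C7–C8, bonds the direct plan never forms: an intramolecular [5+2] cycloaddition of a 3-oxidopyrylium (from a 2,5-disubstituted furan) with a 1,1-disubstituted alkene, so the five- and the seven-membered ring arise together in one step.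
3. The feature that allows this: C7 and C6 (the α-ketol carbons), C5, C4 and C3a are the five ring carbons of a 3-oxidopyrylium (C6 the oxido carbon, C7 and C3a on the ring oxygen), and C8a=C8 (the quaternary methyl carbon and its CH2) sits three atoms (C3, C2, C1) from C3a.
4. The furan side chain is cut at C3–furan (organocatalytic Friedel–Crafts addition to an enal with α-chlorination, which sets C3 and C2) and at C1–C8a (epoxide opening by an isopropenyl Grignard reagent).
5. The weak steps do not occur: there is no ene reaction; C8a is set by a stereocentre (C3) on the reacting pyrylium carbon; C6 is set on a rigid oxygen-bridged ketone; the tertiary angelate is made by trapping the alkoxide of the methyl addition before the ketone exists, and only a secondary allylic alcohol is acylated at the end.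

Key step: step 5

Remark: compound 1 is taken as a catalogue chemical (otherwise one silylation of furfuryl alcohol); carbon numbers C1–C8a are those of the azulene skeleton of the target and are used for all intermediates.

Step 1
Reactants: 1 tert-butyl(furan-2-ylmethoxy)dimethylsilane; 2 (2E)-4-methylpent-2-enal
Product: 5 tert-butyldimethyl({5-[(1R)-2-methyl-1-[(2R)-oxiran-2-yl]propyl]furan-2-yl}methoxy)silane, via chloroaldehyde 3 (not isolated), via chlorohydrin 4 (not isolated)
Conditions: (2S,5S)-5-benzyl-2-tert-butyl-3-methylimidazolidin-4-one·CF3CO2H (20 mol%), 2,3,4,5,6,6-hexachlorocyclohexa-2,4-dien-1-one, EtOAc, −40 °C; then NaBH4, EtOH, −40 → 0 °C; then KOH, EtOH–H2O, rt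
Reagents that add atoms: 2,3,4,5,6,6-hexachlorocyclohexa-2,4-dien-1-one, O=C1C(Cl)=C(Cl)C(Cl)=C(Cl)C1(Cl)Cl (the chlorine of 3 and 4 only)
Why: Organocascade catalysis, in which the imidazolidinone forms the (E)-iminium ion of 2, furan C5 adds in a Friedel–Crafts conjugate addition to the face left open by the benzyl group (sets C3), the same catalyst chlorinates the resulting enamine syn to the new furyl group (sets C2), and NaBH4 reduction followed by base closes the chlorohydrin with inversion at C2, so both stereocentres of the epoxide come from one catalyst.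

Step 2
Reactants: 5 tert-butyldimethyl({5-[(1R)-2-methyl-1-[(2R)-oxiran-2-yl]propyl]furan-2-yl}methoxy)silane; 6 isopropenylmagnesium bromide
Product: 8 tert-butyl({5-[(3R,4S)-4-[(tert-butyldimethylsilyl)oxy]-2,6-dimethylhept-6-en-3-yl]furan-2-yl}methoxy)dimethylsilane, via alcohol 7 (not isolated)
Conditions: 6 (2 equiv), CuI (10 mol%), THF, −30 → 0 °C; aq. NH4Cl; crude 7: TBSOTf, 2,6-lutidine, CH2Cl2, −78 → 0 °C
Reagents that add atoms: tert-butyldimethylsilyl triflate, CC(C)(C)[Si](C)(C)OS(=O)(=O)C(F)(F)F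
Why: Copper-catalysed SN2 opening of the terminal epoxide at its CH2 carbon by the alkenyl Grignard reagent installs the C8a=C8 alkene without touching C2 or C3, and silyl triflate silylation caps the hindered secondary alcohol with a group that cannot act as a neighbouring group in step 8.

Step 3
Reactants: 8 tert-butyl({5-[(3R,4S)-4-[(tert-butyldimethylsilyl)oxy]-2,6-dimethylhept-6-en-3-yl]furan-2-yl}methoxy)dimethylsilane
Product: 9 {5-[(3R,4S)-4-[(tert-butyldimethylsilyl)oxy]-2,6-dimethylhept-6-en-3-yl]furan-2-yl}methanol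
Conditions: HF·pyridine, pyridine, THF, 0 °C
Reagents that add atoms: none
Why: Buffered fluoride should cleave the unhindered primary furfuryl silyl ether much faster than the secondary one, which is flanked by the branched C3 carbon, and so frees the carbinol needed for the Achmatowicz reaction.

Step 4
Reactants: 9 {5-[(3R,4S)-4-[(tert-butyldimethylsilyl)oxy]-2,6-dimethylhept-6-en-3-yl]furan-2-yl}methanol
Product: 11 2-[(3R,4S)-4-[(tert-butyldimethylsilyl)oxy]-2,6-dimethylhept-6-en-3-yl]-5-oxo-5,6-dihydro-2H-pyran-2-yl acetate (both epimers at the acetal carbon), via hydroxypyranone 10 (not isolated)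
Conditions: NBS, NaHCO3, NaOAc, THF–H2O (4:1), 0 °C; then Ac2O, pyridine, DMAP (cat.), CH2Cl2, 0 °C → rt
Reagents that add atoms: water, O; acetic anhydride, CC(=O)OC(C)=O
Why: Achmatowicz rearrangement, in which the furan (far more nucleophilic than the 1,1-disubstituted alkene) is oxidised and hydrolysed to the ene-dione that closes on the primary hydroxyl to the 6-hydroxypyran-3-one, and acetylation of the hemiketal supplies the leaving group for ylide formation, the two acetal epimers converging in step 5.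

Step 5
Reactants: 11 2-[(3R,4S)-4-[(tert-butyldimethylsilyl)oxy]-2,6-dimethylhept-6-en-3-yl]-5-oxo-5,6-dihydro-2H-pyran-2-yl acetate
Product: 13 (2S,3R,3aR,7S,8aS)-2-[(tert-butyldimethylsilyl)oxy]-8a-methyl-3-(propan-2-yl)-1,2,3,7,8,8a-hexahydro-3a,7-epoxyazulen-6-one (oxygen bridge C3a–O–C7, C4=C5 enone), via oxidopyrylium betaine 12 (not isolated)
Conditions: i-Pr2NEt (3 equiv), MeCN (0.01 M), 60 °C
Reagents that add atoms: none
Why: The amine removes the proton next to the ketone and acetate leaves, giving the 3-oxidopyrylium betaine 12, which adds across its two oxygen-bound carbons to the tethered alkene in an intramolecular oxidopyrylium–alkene [5+2] cycloaddition, the closest known reaction type being the cycloaddition of acetoxypyranone-derived betaines that carry an alkenyl chain with stereocentres on the carbon next to the ring oxygen. The seven-membered carbocycle closes by the two [5+2] bonds C7–C8 and C3a–C8a, and the cyclopentane closes at the same time through the three-atom tether C3–C2–C1, which for geometric reasons must lie on the side of the ring oxygen (exo), so the methyl group on C8a is forced endo. The face is chosen by C3, the stereocentre on the pyrylium carbon: allylic 1,3-strain keeps its hydrogen near the ring plane next to the pyrylium C–H and its isopropyl group on the face opposite to the forming C3a–C8a bond, so the tether can reach only one face, and the C2 silyloxy group, trans to the isopropyl group on the new ring, is pseudo-equatorial in that transition state (matched case). C3a, C7 and the quaternary C8a are thereby set relative to C2 and C3, with the C8a methyl cis to the C2 oxygen as in the target. Regiochemistry is fixed by the tether, there is only one alkene, and a hindered, weakly basic amine at high dilution is chosen so that the C3–H next to the pyrylium ring is not epimerised and the betaine does not dimerise.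

Step 6
Reactants: 13 (2S,3R,3aR,7S,8aS)-2-[(tert-butyldimethylsilyl)oxy]-8a-methyl-3-(propan-2-yl)-1,2,3,7,8,8a-hexahydro-3a,7-epoxyazulen-6-one
Product: 14 (2S,3R,3aR,7S,8aS)-2-[(tert-butyldimethylsilyl)oxy]-8a-methyl-3-(propan-2-yl)octahydro-3a,7-epoxyazulen-6-one (C4 and C5 saturated)
Conditions: H2 (1 atm), Pd/C (10%), EtOAc, rt
Reagents that add atoms: none
Why: Heterogeneous hydrogenation should saturate the strained cis-disubstituted enone double bond without creating a stereocentre, and no other reducible group is present.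

Step 7
Reactants: 14 (2S,3R,3aR,7S,8aS)-2-[(tert-butyldimethylsilyl)oxy]-8a-methyl-3-(propan-2-yl)octahydro-3a,7-epoxyazulen-6-one; 15 angelic anhydride
Product: 17 (2S,3R,3aR,6S,7S,8aS)-2-[(tert-butyldimethylsilyl)oxy]-6,8a-dimethyl-3-(propan-2-yl)decahydro-3a,7-epoxyazulen-6-yl (2Z)-2-methylbut-2-enoate, via lithium alkoxide 16 (not isolated)
Conditions: MeLi (1.2 equiv), THF, −78 °C; then 15 (2 equiv), −78 → 0 °C; aq. NH4Cl
Reagents that add atoms: methyllithium, [Li]C
Why: 1,2-Addition of methyllithium to the ketone of the 8-oxabicyclo[3.2.1]octanone should occur from the exo face (the side of the oxygen bridge) because the endo face is blocked by the two-carbon bridge and its endo methyl group, which puts the C6 oxygen cis to the C8a methyl as in the target, and the lithium alkoxide is acylated in the same flask by the anhydride, so the hindered tertiary (Z)-ester forms without a separate acylation of a tertiary alcohol and without a nucleophilic catalyst.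

Step 8
Reactants: 17 (2S,3R,3aR,6S,7S,8aS)-2-[(tert-butyldimethylsilyl)oxy]-6,8a-dimethyl-3-(propan-2-yl)decahydro-3a,7-epoxyazulen-6-yl (2Z)-2-methylbut-2-enoate
Product: 19 (2S,6S,7S,8aS)-2-[(tert-butyldimethylsilyl)oxy]-7-hydroxy-6,8a-dimethyl-3-(propan-2-yl)-1,2,4,5,6,7,8,8a-octahydroazulen-6-yl (2Z)-2-methylbut-2-enoate, via trimethylsilyl ether 18 (not isolated)
Conditions: TMSOTf (1.5 equiv), 2,6-di-tert-butyl-4-methylpyridine (2 equiv), CH2Cl2, −78 → −30 °C; then 0.5 M HCl, THF–H2O, 0 °C
Reagents that add atoms: trimethylsilyl triflate, C[Si](C)(C)OS(=O)(=O)C(F)(F)F (the trimethylsilyl group of 18 only)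
Why: Silyl triflate activation of the bridging ether (eliminative cleavage of a tertiary bicyclic ether, as in acid-mediated openings of cineole-type ethers) should ionise the tertiary C3a–O bond and not the secondary C7–O bond beside the ester-bearing quaternary carbon, and loss of the anti-periplanar C3 proton gives the more substituted C3=C3a alkene inside the five-membered ring, the regiochemistry seen when carotol is dehydrated to daucene, while the C2 silyl ether cannot participate and dilute acid frees the C7 carbinol.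

Step 9
Reactants: 19 (2S,6S,7S,8aS)-2-[(tert-butyldimethylsilyl)oxy]-7-hydroxy-6,8a-dimethyl-3-(propan-2-yl)-1,2,4,5,6,7,8,8a-octahydroazulen-6-yl (2Z)-2-methylbut-2-enoate
Product: 20 (2S,6S,8aR)-2-[(tert-butyldimethylsilyl)oxy]-6,8a-dimethyl-7-oxo-3-(propan-2-yl)-1,2,4,5,6,7,8,8a-octahydroazulen-6-yl (2Z)-2-methylbut-2-enoate
Conditions: Dess–Martin periodinane, NaHCO3, CH2Cl2, 0 °C → rt
Reagents that add atoms: none
Why: Dess–Martin oxidation of the hindered secondary C7 carbinol under buffered, non-basic conditions should give the ketone before the neighbouring tertiary ester can migrate and without α-ketol rearrangement.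

Step 10
Reactants: 20 (2S,6S,8aR)-2-[(tert-butyldimethylsilyl)oxy]-6,8a-dimethyl-7-oxo-3-(propan-2-yl)-1,2,4,5,6,7,8,8a-octahydroazulen-6-yl (2Z)-2-methylbut-2-enoate
Product: 21 (2S,6S,8aR)-2-hydroxy-6,8a-dimethyl-7-oxo-3-(propan-2-yl)-1,2,4,5,6,7,8,8a-octahydroazulen-6-yl (2Z)-2-methylbut-2-enoate
Conditions: HF·pyridine, THF, 0 °C → rt
Reagents that add atoms: none
Why: Acid-buffered fluoride desilylation removes the secondary allylic silyl ether without base, so the tertiary α-acyloxy ketone and the (Z)-ester are left untouched and no stereocentre is affected.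

Step 11
Reactants: 21 (2S,6S,8aR)-2-hydroxy-6,8a-dimethyl-7-oxo-3-(propan-2-yl)-1,2,4,5,6,7,8,8a-octahydroazulen-6-yl (2Z)-2-methylbut-2-enoate; 15 angelic anhydride
Product: 22 (2S,6S,8aR)-6,8a-dimethyl-7-oxo-3-(propan-2-yl)-1,2,4,5,6,7,8,8a-octahydroazulene-2,6-diyl bis[(2Z)-2-methylbut-2-enoate]
Conditions: LiN(SiMe3)2 (1.05 equiv), THF, −78 °C; then 15 (1.5 equiv), −78 → −20 °C; aq. NH4Cl
Reagents that add atoms: none
Why: Acylation of the lithium alkoxide of the secondary allylic alcohol by the anhydride at low temperature (O–H deprotonation being much faster than enolisation of the hindered ketone) esterifies C2 with retention and without Z-to-E isomerisation of either angelate.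

**Compound list**

1 | tert-butyl(furan-2-ylmethoxy)dimethylsilane | CC(C)(C)[Si](C)(C)OCc1ccco1 | starting material
2 | (2E)-4-methylpent-2-enal | CC(C)/C=C/C=O | starting material
3 | (2S,3S)-3-(5-{[(tert-butyldimethylsilyl)oxy]methyl}furan-2-yl)-2-chloro-4-methylpentanal | O=C[C@@H](Cl)[C@@H](C(C)C)c1ccc(CO[Si](C)(C)C(C)(C)C)o1 | intermediate (not isolated)
4 | (2S,3S)-3-(5-{[(tert-butyldimethylsilyl)oxy]methyl}furan-2-yl)-2-chloro-4-methylpentan-1-ol | OC[C@@H](Cl)[C@@H](C(C)C)c1ccc(CO[Si](C)(C)C(C)(C)C)o1 | intermediate (not isolated)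
5 | tert-butyldimethyl({5-[(1R)-2-methyl-1-[(2R)-oxiran-2-yl]propyl]furan-2-yl}methoxy)silane | CC(C)[C@@H](c1ccc(CO[Si](C)(C)C(C)(C)C)o1)[C@@H]1CO1 | intermediate
6 | isopropenylmagnesium bromide (prop-1-en-2-ylmagnesium bromide) | CC(=C)[Mg]Br | starting material
7 | (4S,5R)-5-(5-{[(tert-butyldimethylsilyl)oxy]methyl}furan-2-yl)-2,6-dimethylhept-1-en-4-ol | C=C(C)C[C@H](O)[C@@H](C(C)C)c1ccc(CO[Si](C)(C)C(C)(C)C)o1 | intermediate (not isolated)
8 | tert-butyl({5-[(3R,4S)-4-[(tert-butyldimethylsilyl)oxy]-2,6-dimethylhept-6-en-3-yl]furan-2-yl}methoxy)dimethylsilane | C=C(C)C[C@H](O[Si](C)(C)C(C)(C)C)[C@@H](C(C)C)c1ccc(CO[Si](C)(C)C(C)(C)C)o1 | intermediate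
9 | {5-[(3R,4S)-4-[(tert-butyldimethylsilyl)oxy]-2,6-dimethylhept-6-en-3-yl]furan-2-yl}methanol | C=C(C)C[C@H](O[Si](C)(C)C(C)(C)C)[C@@H](C(C)C)c1ccc(CO)o1 | intermediate
10 | 6-[(3R,4S)-4-[(tert-butyldimethylsilyl)oxy]-2,6-dimethylhept-6-en-3-yl]-6-hydroxy-2H-pyran-3(6H)-one (both C6 epimers) | OC1(OCC(=O)C=C1)[C@H](C(C)C)[C@@H](O[Si](C)(C)C(C)(C)C)CC(C)=C | intermediate (not isolated)
11 | 2-[(3R,4S)-4-[(tert-butyldimethylsilyl)oxy]-2,6-dimethylhept-6-en-3-yl]-5-oxo-5,6-dihydro-2H-pyran-2-yl acetate (both epimers at the acetal carbon) | CC(=O)OC1(OCC(=O)C=C1)[C@H](C(C)C)[C@@H](O[Si](C)(C)C(C)(C)C)CC(C)=C | intermediate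
12 | 6-[(3R,4S)-4-[(tert-butyldimethylsilyl)oxy]-2,6-dimethylhept-6-en-3-yl]pyrylium-3-olate (3-oxidopyrylium betaine) | [O-]c1c[o+]c(cc1)[C@H](C(C)C)[C@@H](O[Si](C)(C)C(C)(C)C)CC(C)=C | intermediate (not isolated)
13 | (2S,3R,3aR,7S,8aS)-2-[(tert-butyldimethylsilyl)oxy]-8a-methyl-3-(propan-2-yl)-1,2,3,7,8,8a-hexahydro-3a,7-epoxyazulen-6-one | O=C1C=C[C@]23O[C@H]1C[C@@]2(C)C[C@H](O[Si](C)(C)C(C)(C)C)[C@H]3C(C)C | intermediate
14 | (2S,3R,3aR,7S,8aS)-2-[(tert-butyldimethylsilyl)oxy]-8a-methyl-3-(propan-2-yl)octahydro-3a,7-epoxyazulen-6-one | O=C1CC[C@]23O[C@H]1C[C@@]2(C)C[C@H](O[Si](C)(C)C(C)(C)C)[C@H]3C(C)C | intermediate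
15 | angelic anhydride, (2Z)-2-methylbut-2-enoic anhydride | C/C=C(/C)C(=O)OC(=O)/C(C)=C\C | starting material
16 | lithium (2S,3R,3aR,6S,7S,8aS)-2-[(tert-butyldimethylsilyl)oxy]-6,8a-dimethyl-3-(propan-2-yl)decahydro-3a,7-epoxyazulen-6-olate | [Li+].[O-][C@@]1(C)CC[C@]23O[C@H]1C[C@@]2(C)C[C@H](O[Si](C)(C)C(C)(C)C)[C@H]3C(C)C | intermediate (not isolated)
17 | (2S,3R,3aR,6S,7S,8aS)-2-[(tert-butyldimethylsilyl)oxy]-6,8a-dimethyl-3-(propan-2-yl)decahydro-3a,7-epoxyazulen-6-yl (2Z)-2-methylbut-2-enoate | C/C=C(/C)C(=O)O[C@@]1(C)CC[C@]23O[C@H]1C[C@@]2(C)C[C@H](O[Si](C)(C)C(C)(C)C)[C@H]3C(C)C | intermediate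
18 | 7-O-trimethylsilyl ether of 19: 2-[(tert-butyldimethylsilyl)oxy]-6,8a-dimethyl-3-(propan-2-yl)-7-[(trimethylsilyl)oxy]-1,2,4,5,6,7,8,8a-octahydroazulen-6-yl (2Z)-2-methylbut-2-enoate, configuration as in 19 | CC(C)(C)[Si](C)(C)O[C@H]1C[C@]2(C)C[C@H](O[Si](C)(C)C)[C@@](C)(OC(=O)/C(C)=C\C)CCC2=C1C(C)C | intermediate (not isolated)
19 | (2S,6S,7S,8aS)-2-[(tert-butyldimethylsilyl)oxy]-7-hydroxy-6,8a-dimethyl-3-(propan-2-yl)-1,2,4,5,6,7,8,8a-octahydroazulen-6-yl (2Z)-2-methylbut-2-enoate | CC(C)(C)[Si](C)(C)O[C@H]1C[C@]2(C)C[C@H](O)[C@@](C)(OC(=O)/C(C)=C\C)CCC2=C1C(C)C | intermediate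
20 | (2S,6S,8aR)-2-[(tert-butyldimethylsilyl)oxy]-6,8a-dimethyl-7-oxo-3-(propan-2-yl)-1,2,4,5,6,7,8,8a-octahydroazulen-6-yl (2Z)-2-methylbut-2-enoate | CC(C)(C)[Si](C)(C)O[C@H]1C[C@]2(C)CC(=O)[C@@](C)(OC(=O)/C(C)=C\C)CCC2=C1C(C)C | intermediate
21 | (2S,6S,8aR)-2-hydroxy-6,8a-dimethyl-7-oxo-3-(propan-2-yl)-1,2,4,5,6,7,8,8a-octahydroazulen-6-yl (2Z)-2-methylbut-2-enoate | O[C@H]1C[C@]2(C)CC(=O)[C@@](C)(OC(=O)/C(C)=C\C)CCC2=C1C(C)C | intermediate
22 | (2S,6S,8aR)-6,8a-dimethyl-7-oxo-3-(propan-2-yl)-1,2,4,5,6,7,8,8a-octahydroazulene-2,6-diyl bis[(2Z)-2-methylbut-2-enoate] | C/C=C(/C)C(=O)O[C@H]1C[C@]2(C)CC(=O)[C@@](C)(OC(=O)/C(C)=C\C)CCC2=C1C(C)C | target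

Total step count: 11. Longest linear sequence: 11 steps (from 1 and 2 to 22; 6 and 15 are bought).

**Steps most likely to fail**

Step 8 (eliminative opening of the oxygen bridge). The tertiary cation at C3a may lose a proton from C4 and give the less substituted alkene, a group may shift from the neighbouring quaternary carbon C8a, or the allylic silyl ether may ionise once the alkene is there. The fallback sets out from 17 and comes back at 21, and opens the bridge by an E1cB elimination that can only give the C3=C3a alkene. HF·pyridine (THF) would free the C2 carbinol to give (2S,3R,3aR,6S,7S,8aR)-2-hydroxy-6,8a-dimethyl-3-(propan-2-yl)decahydro-3a,7-epoxyazulen-6-yl (2Z)-2-methylbut-2-enoate F1. Dess–Martin periodinane would give the β-alkoxy ketone (3S,3aR,6S,7S,8aS)-6,8a-dimethyl-2-oxo-3-(propan-2-yl)decahydro-3a,7-epoxyazulen-6-yl (2Z)-2-methylbut-2-enoate F2. DBU (CH2Cl2, 0 °C) would expel the bridging alkoxide from the C3 enolate to give the hydroxy enone (6S,7S,8aS)-7-hydroxy-6,8a-dimethyl-2-oxo-3-(propan-2-yl)-1,2,4,5,6,7,8,8a-octahydroazulen-6-yl (2Z)-2-methylbut-2-enoate F3, which would be oxidised at once (Dess–Martin periodinane) to the enedione (6S,8aR)-6,8a-dimethyl-2,7-dioxo-3-(propan-2-yl)-1,2,4,5,6,7,8,8a-octahydroazulen-6-yl (2Z)-2-methylbut-2-enoate F4. Corey–Bakshi–Shibata reduction ((R)-2-methyl-CBS-oxazaborolidine, BH3·SMe2, −30 °C) of the enone carbonyl anti to the angular methyl group, with the hindered C7 ketone left alone, would then give 21; the price is that C2 is erased and set again by a reagent.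

Step 5 (the cycloaddition). The betaine may be deprotonated reversibly next to the pyrylium ring, which would erase the controlling C3 centre or lead to an alkylidene pyranone, and it may dimerise if the unactivated 1,1-disubstituted alkene adds slowly. The fallback sets out from 10 and comes back at 14, and makes the dipole as a carbonyl ylide under neutral conditions. Zn in AcOH would reduce the enone double bond of crude 10 to (6R,7S)-7-[(tert-butyldimethylsilyl)oxy]-1-hydroxy-9-methyl-6-(propan-2-yl)dec-9-ene-2,5-dione F5 (in equilibrium with its lactol). NaIO4 (THF–H2O) would cleave its α-ketol end to (5R,6S)-6-[(tert-butyldimethylsilyl)oxy]-8-methyl-4-oxo-5-(propan-2-yl)non-8-enoic acid F6. Isobutyl chloroformate and Et3N, then CH2N2, would give (6R,7S)-7-[(tert-butyldimethylsilyl)oxy]-1-diazo-9-methyl-6-(propan-2-yl)dec-9-ene-2,5-dione F7. Rh2(OAc)4 (1 mol%, CH2Cl2, rt) would form the six-membered carbonyl ylide from the carbenoid and the C3a ketone, and its intramolecular cycloaddition to the tethered alkene, under the same allylic-strain control by C3, would give the saturated bridged ketone 14 directly.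

Step 1 (the organocascade). The silyloxymethylfuran may add too slowly to the β-branched iminium ion, the acid co-catalyst may cleave the furfuryl silyl ether, or the chlorination may lose diastereoselectivity. The fallback sets out from 2 and 1 and comes back at 5, and uses an auxiliary in place of the catalyst. NaClO2 (NaH2PO4, 2-methylbut-2-ene, t-BuOH–H2O) would oxidise 2 to (2E)-4-methylpent-2-enoic acid F8, and pivaloyl chloride/Et3N, then (4S)-4-phenyl-1,3-oxazolidin-2-one with LiCl, would give (4S)-3-[(2E)-4-methylpent-2-enoyl]-4-phenyl-1,3-oxazolidin-2-one F9. Furan 1 would be lithiated at C5 (n-BuLi, THF, 0 °C), transmetallated with MgBr2·OEt2 and added to F9 in the presence of CuBr·SMe2 (THF–Me2S, −20 °C), and the enolate would be brominated in the same flask with N-bromosuccinimide (−78 °C) to give (4S)-3-[(2S,3S)-2-bromo-3-(5-{[(tert-butyldimethylsilyl)oxy]methyl}furan-2-yl)-4-methylpentanoyl]-4-phenyl-1,3-oxazolidin-2-one F10. The furyl group and the bromine both enter anti to the phenyl group of the auxiliary, which is the relative configuration needed. LiBH4 (THF, MeOH, 0 °C) would release the auxiliary and give (2S,3S)-2-bromo-3-(5-{[(tert-butyldimethylsilyl)oxy]methyl}furan-2-yl)-4-methylpentan-1-ol F11, and K2CO3 in MeOH would close it with inversion at C2 to epoxide 5.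

**Further compounds**

F1 | step 8 | (2S,3R,3aR,6S,7S,8aR)-2-hydroxy-6,8a-dimethyl-3-(propan-2-yl)decahydro-3a,7-epoxyazulen-6-yl (2Z)-2-methylbut-2-enoate | C/C=C(/C)C(=O)O[C@@]1(C)CC[C@]23O[C@H]1C[C@@]2(C)C[C@H](O)[C@H]3C(C)C
F2 | step 8 | (3S,3aR,6S,7S,8aS)-6,8a-dimethyl-2-oxo-3-(propan-2-yl)decahydro-3a,7-epoxyazulen-6-yl (2Z)-2-methylbut-2-enoate | C/C=C(/C)C(=O)O[C@@]1(C)CC[C@]23O[C@H]1C[C@@]2(C)CC(=O)[C@H]3C(C)C
F3 | step 8 | (6S,7S,8aS)-7-hydroxy-6,8a-dimethyl-2-oxo-3-(propan-2-yl)-1,2,4,5,6,7,8,8a-octahydroazulen-6-yl (2Z)-2-methylbut-2-enoate | O=C1C[C@]2(C)C[C@H](O)[C@@](C)(OC(=O)/C(C)=C\C)CCC2=C1C(C)C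
F4 | step 8 | (6S,8aR)-6,8a-dimethyl-2,7-dioxo-3-(propan-2-yl)-1,2,4,5,6,7,8,8a-octahydroazulen-6-yl (2Z)-2-methylbut-2-enoate | O=C1C[C@]2(C)CC(=O)[C@@](C)(OC(=O)/C(C)=C\C)CCC2=C1C(C)C
F5 | step 5 | (6R,7S)-7-[(tert-butyldimethylsilyl)oxy]-1-hydroxy-9-methyl-6-(propan-2-yl)dec-9-ene-2,5-dione | OCC(=O)CCC(=O)[C@H](C(C)C)[C@@H](O[Si](C)(C)C(C)(C)C)CC(C)=C
F6 | step 5 | (5R,6S)-6-[(tert-butyldimethylsilyl)oxy]-8-methyl-4-oxo-5-(propan-2-yl)non-8-enoic acid | OC(=O)CCC(=O)[C@H](C(C)C)[C@@H](O[Si](C)(C)C(C)(C)C)CC(C)=C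
F7 | step 5 | (6R,7S)-7-[(tert-butyldimethylsilyl)oxy]-1-diazo-9-methyl-6-(propan-2-yl)dec-9-ene-2,5-dione | [N-]=[N+]=CC(=O)CCC(=O)[C@H](C(C)C)[C@@H](O[Si](C)(C)C(C)(C)C)CC(C)=C
F8 | step 1 | (2E)-4-methylpent-2-enoic acid | CC(C)/C=C/C(=O)O
F9 | step 1 | (4S)-3-[(2E)-4-methylpent-2-enoyl]-4-phenyl-1,3-oxazolidin-2-one | CC(C)/C=C/C(=O)N1[C@@H](c2ccccc2)COC1=O
F10 | step 1 | (4S)-3-[(2S,3S)-2-bromo-3-(5-{[(tert-butyldimethylsilyl)oxy]methyl}furan-2-yl)-4-methylpentanoyl]-4-phenyl-1,3-oxazolidin-2-one | CC(C)[C@@H](c1ccc(CO[Si](C)(C)C(C)(C)C)o1)[C@H](Br)C(=O)N1[C@@H](c2ccccc2)COC1=O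
F11 | step 1 | (2S,3S)-2-bromo-3-(5-{[(tert-butyldimethylsilyl)oxy]methyl}furan-2-yl)-4-methylpentan-1-ol | OC[C@@H](Br)[C@@H](C(C)C)c1ccc(CO[Si](C)(C)C(C)(C)C)o1
A1 | direct plan | (S)-linalool, (3S)-3,7-dimethylocta-1,6-dien-3-ol | C=C[C@@](C)(O)CCC=C(C)C
A2 | direct plan | (6S)-6-[(tert-butyldimethylsilyl)oxy]-2,6-dimethyloct-1-ene-3,7-dione | CC(=O)[C@@](C)(O[Si](C)(C)C(C)(C)C)CCC(=O)C(C)=C
A3 | direct plan | (3S,6E)-3,6-bis[(tert-butyldimethylsilyl)oxy]-1-diazo-3,7,11-trimethyldodec-6-en-9-yn-2-one | [N-]=[N+]=CC(=O)[C@@](C)(O[Si](C)(C)C(C)(C)C)CC/C(O[Si](C)(C)C(C)(C)C)=C(/C)CC#CC(C)C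
A4 | direct plan | (2R,5S)-5-[(tert-butyldimethylsilyl)oxy]-2,5-dimethyl-2-(4-methylpent-2-yn-1-yl)cycloheptane-1,4-dione | O=C1[C@@](C)(O[Si](C)(C)C(C)(C)C)CCC(=O)[C@](C)(CC#CC(C)C)C1
A5 | direct plan | (2S,6S,8aR)-2,6-dihydroxy-6,8a-dimethyl-3-(propan-2-yl)-1,4,5,6,8,8a-hexahydroazulen-7(2H)-one | O[C@H]1C[C@]2(C)CC(=O)[C@@](C)(O)CCC2=C1C(C)C
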